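**Retrosynthetic overview**
- The oxolane ring is closed last: C2–O1 bond by acid-mediated capture of a benzylic cation by a primary alcohol (sets C2), on an acyclic triol that comes from hydride reduction of an aldol lactone.
- The aldol lactone comes from a β-silyloxy-β-arylmethyl-γ-butyrolactone enolate and silyl-protected vanillin (C2–C3 bond, sets C3).
- The γ-butyrolactone comes from a prochiral 3,3-disubstituted oxetane by enantioselective ring-expansion carbonylation (key step, four- to five-membered ring, sets C4).
- The oxetane comes from an aryl Grignard reagent and the spiro-epoxide of oxetan-3-one; both aryl units derive from catechol through one protected 4-bromoguaiacol.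
- Ring order: oxetane (bought) → γ-lactone (ring expansion) → opened by reduction → oxolane.

Assumption: target atoms are numbered O1, C2 (aryl), C3 (CH2OH), C4 (OH and arylmethyl), C5; the SMILES is read as (2S,3R,4S), i.e. aryl trans to CH2OH and CH2OH cis to arylmethyl (trans to the tertiary OH).

**Step 1**
Reactants: 1 benzene-1,2-diol (catechol)
Product: 2 2-methoxyphenol
Conditions: MeI (1.0 equiv), K2CO3 (1.0 equiv), acetone, reflux; 2 separated from dimethyl ether by extraction into aq. NaOH
Reagents that add atoms: iodomethane, CI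
Why: Williamson ether synthesis; with one equivalent of base and MeI the catechol mono-anion is methylated once, because the product phenol is less acidic than catechol.

**Step 2**
Reactants: 2 2-methoxyphenol
Product: 3 4-bromo-2-methoxyphenol
Conditions: NBS (1.0 equiv), MeCN, 0 °C → rt
Reagents that add atoms: N-bromosuccinimide, O=C1CCC(=O)N1Br
Why: electrophilic aromatic bromination; the free OH directs more strongly than OMe, so bromine enters para to OH and gives the 1,2,4-pattern needed for both aryl rings.

**Step 3**
Reactants: 3 4-bromo-2-methoxyphenol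
Product: 4 tert-butyl(4-bromo-2-methoxyphenoxy)dimethylsilane
Conditions: TBSCl, imidazole, DMF, rt
Reagents that add atoms: tert-butyl(chloro)dimethylsilane, CC(C)(C)[Si](C)(C)Cl
Why: silyl ether formation (phenol protection), so the ring can carry a carbanion in steps 4 and 6 and a benzylic cation in step 10.

**Step 4**
Reactants: 4 tert-butyl(4-bromo-2-methoxyphenoxy)dimethylsilane
Product: 6 4-[(tert-butyldimethylsilyl)oxy]-3-methoxybenzaldehyde, via aryllithium 5 (not isolated)
Conditions: n-BuLi, THF, −78 °C; DMF, −78 °C → 0 °C; aq. work-up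
Reagents that add atoms: N,N-dimethylformamide, CN(C)C=O
Why: bromine–lithium exchange followed by formylation of the aryllithium with DMF (Bouveault aldehyde synthesis).

**Step 5**
Reactants: 7 oxetan-3-one
Product: 8 1,5-dioxaspiro[2.3]hexane
Conditions: Me3SI, KN(SiMe3)2, THF, 0 °C; then 7, 0 °C → rt; salts filtered off, product distilled and used as a titrated THF solution
Reagents that add atoms: trimethylsulfonium iodide, C[S+](C)C.[I-]
Why: Corey–Chaykovsky epoxidation; the sulfonium methylide adds to the strained ketone and the betaine closes to the spiro-epoxide (no stereocentre).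

**Step 6**
Reactants: 4 tert-butyl(4-bromo-2-methoxyphenoxy)dimethylsilane; 8 1,5-dioxaspiro[2.3]hexane
Product: 11 tert-butyl(2-methoxy-4-{[3-(trimethylsilyloxy)oxetan-3-yl]methyl}phenoxy)dimethylsilane, via arylmagnesium bromide 9 (not isolated), via magnesium alkoxide 10 (not isolated)
Conditions: 4, Mg, LiCl, THF, rt; CuI (10 mol%), 8, −30 → 0 °C; then Me3SiCl, DMPU, 0 °C → rt
Reagents that add atoms: chlorotrimethylsilane, C[Si](C)(C)Cl
Why: copper-catalysed Grignard opening of a 2,2-disubstituted epoxide at its CH2 group (SN2), with the oxetane inert in the absence of a strong Lewis acid, then O-silylation of the tertiary alkoxide in the same flask; 11 is achiral but prochiral.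

**Step 7 (key step)**
Reactants: 11 tert-butyl(2-methoxy-4-{[3-(trimethylsilyloxy)oxetan-3-yl]methyl}phenoxy)dimethylsilane
Product: 12 (4S)-4-{[4-(tert-butyldimethylsilyloxy)-3-methoxyphenyl]methyl}-4-(trimethylsilyloxy)oxolan-2-one
Conditions: CO (60 bar), 5 mol% [(salen)Cr(THF)2][Co(CO)4] made in the flask from (salen)CrCl and NaCo(CO)4, DME, 60 °C (salen = trans-N,N′-bis(3,5-di-tert-butylsalicylidene)cyclohexane-1,2-diaminate, used as whichever enantiomer delivers (S)-12)
Reagents that add atoms: carbon monoxide, [C-]#[O+]
Why: Proposed new method: enantioselective desymmetrising ring-expansion carbonylation of a prochiral 3,3-disubstituted oxetane. The cationic chiral (salen)Cr Lewis acid (trivalent chromium) binds the oxetane oxygen and the paired Co(CO)4− opens the ring by SN2 attack at one of the two enantiotopic CH2 groups; this is the enantio-determining event, with the salen pocket distinguishing the compact OSiMe3 from the long arylmethyl arm on C3. CO then inserts into the C–Co bond (1,2-alkyl shift to CO) and the chromium alkoxide closes onto the acyl cobalt to release the five-membered lactone with the quaternary carbinol centre S; the alkylcobalt has no β-hydrogen, so ketone formation is shut off. The closest known reactions are the achiral [Lewis acid][Co(CO)4]-catalysed carbonylation of oxetanes to γ-butyrolactones, the enantioselective carbonylation of meso-epoxides to β-lactones with chiral Lewis acid/cobaltate pairs, and chiral-Lewis-acid desymmetrising openings of 3-substituted oxetanes. Which ligand enantiomer gives (S)-12 cannot be predicted and must be found by experiment (both are available).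

**Step 8**
Reactants: 12 (4S)-4-{[4-(tert-butyldimethylsilyloxy)-3-methoxyphenyl]methyl}-4-(trimethylsilyloxy)oxolan-2-one; 6 4-[(tert-butyldimethylsilyl)oxy]-3-methoxybenzaldehyde
Product: 14 (3R,4S)-3-{[4-(tert-butyldimethylsilyloxy)-3-methoxyphenyl](hydroxy)methyl}-4-{[4-(tert-butyldimethylsilyloxy)-3-methoxyphenyl]methyl}-4-(trimethylsilyloxy)oxolan-2-one (carbinol centre as a mixture), via lithium enolate 13 (not isolated)
Conditions: LiN(i-Pr)2 (1.1 equiv), THF, −78 °C; 6, −78 °C, 30 min; AcOH quench at −78 °C
Reagents that add atoms: none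
Why: lithium enolate aldol addition; the aldehyde is expected to add on the enolate face that carries OSiMe3, anti to the arylmethyl arm on C4 (the larger group and the better σ-donor), which makes C3 R. This facial preference is an argument, not a precedent. The carbinol centre forms as a mixture that does not matter because it is reset in step 10.

**Step 9**
Reactants: 14 (3R,4S)-aldol lactone
Product: 15 (2R,3S)-1-[4-(tert-butyldimethylsilyloxy)-3-methoxyphenyl]-3-{[4-(tert-butyldimethylsilyloxy)-3-methoxyphenyl]methyl}-2-(hydroxymethyl)-3-(trimethylsilyloxy)butane-1,4-diol (C1 as a mixture)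
Conditions: LiAlH4, THF, −10 → 0 °C; H2O/aq. NaOH work-up
Reagents that add atoms: none
Why: hydride reduction of the lactone to the 1,4-diol, faster than retro-aldol at low temperature; C3 and C4 are untouched.

**Step 10**
Reactants: 15 (2R,3S)-triol
Product: 17 (3S,4R,5S)-5-(4-hydroxy-3-methoxyphenyl)-3-[(4-hydroxy-3-methoxyphenyl)methyl]-4-(hydroxymethyl)oxolan-3-ol (olivil; the target), via tris-silyl olivil 16 (not isolated)
Conditions: 10-camphorsulfonic acid (10 mol%), CH2Cl2, −20 → 0 °C; then Bu4NF (4 equiv), THF, 0 °C → rt; aq. work-up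
Reagents that add atoms: none
Why: acid-catalysed SN1 cycloetherification; the 4-silyloxy-3-methoxybenzyl cation is captured by the primary hydroxyl on the CH2 attached to C4 (five-membered ring; the other hydroxyls would give four-membered rings), anti to the C3 CH2OH and the C4 arylmethyl group. This sets C2 as S (2,3-trans) from either carbinol epimer. Fluoride desilylation then removes all three silyl groups without further acid, which would otherwise close the aryltetralin by Friedel–Crafts attack.

**Compound list**
1 | benzene-1,2-diol (catechol) | Oc1ccccc1O | starting material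
2 | 2-methoxyphenol | COc1ccccc1O | intermediate
3 | 4-bromo-2-methoxyphenol | COc1cc(Br)ccc1O | intermediate
4 | tert-butyl(4-bromo-2-methoxyphenoxy)dimethylsilane | COc1cc(Br)ccc1O[Si](C)(C)C(C)(C)C | intermediate
5 | [4-(tert-butyldimethylsilyloxy)-3-methoxyphenyl]lithium (not isolated) | [Li]c1ccc(O[Si](C)(C)C(C)(C)C)c(OC)c1 | intermediate
6 | 4-[(tert-butyldimethylsilyl)oxy]-3-methoxybenzaldehyde | COc1cc(C=O)ccc1O[Si](C)(C)C(C)(C)C | intermediate
7 | oxetan-3-one | O=C1COC1 | starting material
8 | 1,5-dioxaspiro[2.3]hexane | C1OC12COC2 | intermediate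
9 | [4-(tert-butyldimethylsilyloxy)-3-methoxyphenyl]magnesium bromide (not isolated) | COc1cc([Mg]Br)ccc1O[Si](C)(C)C(C)(C)C | intermediate
10 | bromomagnesium 3-{[4-(tert-butyldimethylsilyloxy)-3-methoxyphenyl]methyl}oxetan-3-olate (not isolated) | COc1cc(CC2(O[Mg]Br)COC2)ccc1O[Si](C)(C)C(C)(C)C | intermediate
11 | tert-butyl(2-methoxy-4-{[3-(trimethylsilyloxy)oxetan-3-yl]methyl}phenoxy)dimethylsilane | COc1cc(CC2(O[Si](C)(C)C)COC2)ccc1O[Si](C)(C)C(C)(C)C | intermediate
12 | (4S)-4-{[4-(tert-butyldimethylsilyloxy)-3-methoxyphenyl]methyl}-4-(trimethylsilyloxy)oxolan-2-one | COc1cc(C[C@@]2(O[Si](C)(C)C)COC(=O)C2)ccc1O[Si](C)(C)C(C)(C)C | intermediate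
13 | lithium enolate of 12 (not isolated) | COc1cc(C[C@@]2(O[Si](C)(C)C)COC(O[Li])=C2)ccc1O[Si](C)(C)C(C)(C)C | intermediate
14 | (3R,4S)-3-{[4-(tert-butyldimethylsilyloxy)-3-methoxyphenyl](hydroxy)methyl}-4-{[4-(tert-butyldimethylsilyloxy)-3-methoxyphenyl]methyl}-4-(trimethylsilyloxy)oxolan-2-one, carbinol epimers | COc1cc(C[C@@]2(O[Si](C)(C)C)COC(=O)[C@@H]2C(O)c3ccc(O[Si](C)(C)C(C)(C)C)c(OC)c3)ccc1O[Si](C)(C)C(C)(C)C | intermediate
15 | (2R,3S)-1-[4-(tert-butyldimethylsilyloxy)-3-methoxyphenyl]-3-{[4-(tert-butyldimethylsilyloxy)-3-methoxyphenyl]methyl}-2-(hydroxymethyl)-3-(trimethylsilyloxy)butane-1,4-diol, C1 epimers | COc1cc(C[C@@](O[Si](C)(C)C)(CO)[C@H](CO)C(O)c2ccc(O[Si](C)(C)C(C)(C)C)c(OC)c2)ccc1O[Si](C)(C)C(C)(C)C | intermediate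
16 | [(2S,3R,4S)-2-[4-(tert-butyldimethylsilyloxy)-3-methoxyphenyl]-4-{[4-(tert-butyldimethylsilyloxy)-3-methoxyphenyl]methyl}-4-(trimethylsilyloxy)oxolan-3-yl]methanol (not isolated) | COc1cc(C[C@@]2(O[Si](C)(C)C)CO[C@H](c3ccc(O[Si](C)(C)C(C)(C)C)c(OC)c3)[C@H]2CO)ccc1O[Si](C)(C)C(C)(C)C | intermediate
17 | (3S,4R,5S)-5-(4-hydroxy-3-methoxyphenyl)-3-[(4-hydroxy-3-methoxyphenyl)methyl]-4-(hydroxymethyl)oxolan-3-ol | COc1cc(C[C@@]2(O)CO[C@H](c3ccc(O)c(OC)c3)[C@H]2CO)ccc1O | target

**Totals**
Total steps: 10. Longest linear sequence: 8 (steps 1, 2, 3, 6, 7, 8, 9, 10); steps 4 and 5 are side branches.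

**Steps most likely to fail**

Step 7 (the proposed new step). The risks are low enantioselectivity, Lewis-acid-induced oligomerisation of the oxetane, and O-to-O silyl shift in the ring-opened intermediate. The fallback uses known chemistry only and gives up catalyst control of the stereocentre. It sets out from 11: the ring-expansion carbonylation is run with the known achiral ion pair [(salph)Al(THF)2][Co(CO)4] (salph = N,N′-bis(3,5-di-tert-butylsalicylidene)benzene-1,2-diaminate) under CO to give the racemic lactone F1. The enantiomers are separated by preparative chiral SFC; the (R)-lactone F2 is set aside and the (S)-enantiomer is 12, where the route resumes.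

Step 8. The risk is that the enolate 13 is attacked on the other face (anti to OSiMe3, syn to arylmethyl) or unselectively; β-elimination of the silyloxy group above −78 °C is a second risk. The fallback sets out from 12 and swaps the roles of the two lactone carbons, so that the opposite enolate face becomes the productive one. Enolate 13 is trapped with monomeric formaldehyde to give the hydroxymethyl lactone F3, in which CH2OH must be trans to OSiMe3. F3 is reduced with i-Bu2AlH (CH2Cl2, −78 °C) to the lactol F4, and excess Grignard reagent 9 opens the lactol and adds to the aldehyde. The lactone carbonyl thus becomes C2 instead of the CH2OH carbon, and the sequence comes back at 15. This hedges a wrong facial preference; it does not help if the preference is simply weak.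

Step 6. The risks are the handling of the volatile, water-miscible epoxide 8, bromide-induced opening of 8 followed by ring expansion to oxolan-3-one, and slow silylation of the hindered magnesium alkoxide. The fallback forms the same C–C bond at a carbonyl instead of an epoxide and sets out from aldehyde 6 and ketone 7. Aldehyde 6 is reduced with NaBH4 to the benzylic alcohol F5, which SOCl2 converts into the benzylic chloride F6. Mg gives the benzylic Grignard reagent F7, which adds to oxetan-3-one 7 to give the chloromagnesium alkoxide F8. Silylation in the flask with Me3SiCl comes back at 11; step 5 is then not needed.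

**Further compounds**
F1 | step 7 | racemic 4-{[4-(tert-butyldimethylsilyloxy)-3-methoxyphenyl]methyl}-4-(trimethylsilyloxy)oxolan-2-one | COc1cc(CC2(O[Si](C)(C)C)COC(=O)C2)ccc1O[Si](C)(C)C(C)(C)C
F2 | step 7 | (4R)-4-{[4-(tert-butyldimethylsilyloxy)-3-methoxyphenyl]methyl}-4-(trimethylsilyloxy)oxolan-2-one | COc1cc(C[C@]2(O[Si](C)(C)C)COC(=O)C2)ccc1O[Si](C)(C)C(C)(C)C
F3 | step 8 | (3S,4S)-4-{[4-(tert-butyldimethylsilyloxy)-3-methoxyphenyl]methyl}-3-(hydroxymethyl)-4-(trimethylsilyloxy)oxolan-2-one | COc1cc(C[C@@]2(O[Si](C)(C)C)COC(=O)[C@H]2CO)ccc1O[Si](C)(C)C(C)(C)C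
F4 | step 8 | (3S,4S)-4-{[4-(tert-butyldimethylsilyloxy)-3-methoxyphenyl]methyl}-3-(hydroxymethyl)-4-(trimethylsilyloxy)oxolan-2-ol, anomer mixture | COc1cc(C[C@@]2(O[Si](C)(C)C)COC(O)[C@H]2CO)ccc1O[Si](C)(C)C(C)(C)C
F5 | step 6 | [4-(tert-butyldimethylsilyloxy)-3-methoxyphenyl]methanol | COc1cc(CO)ccc1O[Si](C)(C)C(C)(C)C
F6 | step 6 | tert-butyl[4-(chloromethyl)-2-methoxyphenoxy]dimethylsilane | COc1cc(CCl)ccc1O[Si](C)(C)C(C)(C)C
F7 | step 6 | {[4-(tert-butyldimethylsilyloxy)-3-methoxyphenyl]methyl}magnesium chloride | COc1cc(C[Mg]Cl)ccc1O[Si](C)(C)C(C)(C)C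
F8 | step 6 | chloromagnesium 3-{[4-(tert-butyldimethylsilyloxy)-3-methoxyphenyl]methyl}oxetan-3-olate | COc1cc(CC2(O[Mg]Cl)COC2)ccc1O[Si](C)(C)C(C)(C)C
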